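Bilobetin is cut at the C2–C3 bond of each pyranone (ring C of both flavone units), while the C3'–C8 biaryl bond is kept as the core. The precursor is a biaryl bis-ester: every future O1 carries the aroyl group that becomes C2 together with its ring B, and sits ortho to a ring A acetyl group that supplies C3 and C4; the remaining phenols are isopropyl ethers and O4' is already methylated. One treatment with base shifts both acyl groups from oxygen to carbon, making both C2–C3 bonds and freeing both O1 phenols. Only the oxygen beside the biaryl carbon is acylated in the 8-linked unit, so closure can give only the C8 isomer.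

Key step: step 7

Assumption: the C3'–C8 axis is treated as freely rotating (the target carries no stereodescriptor), and the 1,3-diketones, drawn in the diketo form, are expected to exist largely as chelated enols.

Step 1
Reactants: 1 2,4,6-trihydroxyacetophenone
Product: 2 1-(2-hydroxy-4,6-diisopropoxyphenyl)ethanone
Conditions: 2-bromopropane (2.3 equiv), K2CO3 (2.5 equiv), N,N-dimethylformamide, 60 °C
Reagents that add atoms: 2-bromopropane, CC(C)Br
Why: Williamson ether synthesis in which the 4-hydroxyl and one ortho hydroxyl are alkylated while the last ortho hydroxyl, locked in a hydrogen bond to the acetyl carbonyl, should stay free, and a secondary bromide should give little C-alkylation.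

Step 2
Reactants: 2 1-(2-hydroxy-4,6-diisopropoxyphenyl)ethanone
Product: 3 1-(2-hydroxy-3-iodo-4,6-diisopropoxyphenyl)ethanone
Conditions: benzyltrimethylammonium dichloroiodate (1.0 equiv), CaCO3 (1.5 equiv), CH2Cl2–MeOH, rt
Reagents that add atoms: benzyltrimethylammonium dichloroiodate, C[N+](C)(C)Cc1ccccc1.Cl[I-]Cl
Why: Electrophilic aromatic iodination directed ortho to the free phenol (C3), the other open site C5 being shielded by two flanking isopropoxy groups; the same ortho-to-phenol selectivity is known for the dimethyl ether analogue.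

Step 3
Reactants: 3 1-(2-hydroxy-3-iodo-4,6-diisopropoxyphenyl)ethanone, 4 4-isopropoxybenzoic acid
Product: 6 6-acetyl-2-iodo-3,5-diisopropoxyphenyl 4-isopropoxybenzoate, via 4-isopropoxybenzoyl chloride 5 (not isolated)
Conditions: 4, (COCl)2, cat. N,N-dimethylformamide, CH2Cl2, 0 °C to rt, evaporate; then 3, Et3N, 4-(dimethylamino)pyridine, CH2Cl2, rt to 40 °C
Reagents that add atoms: none
Why: Acid chloride formation followed by nucleophile-catalysed O-acylation through the acylpyridinium ion, a forcing but standard way to esterify a phenol that is hydrogen-bonded and flanked by iodine and acetyl.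

Step 4
Reactants: 2 1-(2-hydroxy-4,6-diisopropoxyphenyl)ethanone, 7 3-bromo-4-methoxybenzoic acid
Product: 8 2-acetyl-3,5-diisopropoxyphenyl 3-bromo-4-methoxybenzoate
Conditions: N,N'-dicyclohexylcarbodiimide (1.2 equiv), 4-(dimethylamino)pyridine (0.1 equiv), CH2Cl2, 0 °C to rt
Reagents that add atoms: none
Why: Steglich esterification, in which the O-acylisourea is relayed through the acylpyridinium ion to the singly flanked phenol of 2 under neutral conditions that leave the aryl bromide and the ketone untouched.

Step 5
Reactants: 8 2-acetyl-3,5-diisopropoxyphenyl 3-bromo-4-methoxybenzoate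
Product: 9 2-acetyl-3,5-diisopropoxyphenyl 4-methoxy-3-(4,4,5,5-tetramethyl-1,3,2-dioxaborolan-2-yl)benzoate
Conditions: bis(pinacolato)diboron (1.2 equiv), PdCl2(dppf) (3 mol %), KOAc (3 equiv), 1,4-dioxane, 85 °C
Reagents that add atoms: bis(pinacolato)diboron, CC1(C)OB(OC1(C)C)B1OC(C)(C)C(C)(C)O1
Why: Miyaura borylation (oxidative addition of the aryl bromide to zerovalent palladium, acetate-assisted transmetalation with the diboron, reductive elimination), with an acetate base too weak to enolise the ketone or cleave the aryl ester.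

Step 6
Reactants: 6 6-acetyl-2-iodo-3,5-diisopropoxyphenyl 4-isopropoxybenzoate, 9 2-acetyl-3,5-diisopropoxyphenyl 4-methoxy-3-(4,4,5,5-tetramethyl-1,3,2-dioxaborolan-2-yl)benzoate
Product: 10 2-acetyl-3,5-diisopropoxyphenyl 3-[3-acetyl-4,6-diisopropoxy-2-(4-isopropoxybenzoyloxy)phenyl]-4-methoxybenzoate
Conditions: Pd2(dba)3 (2.5 mol %), 2-dicyclohexylphosphino-2',6'-dimethoxybiphenyl (SPhos, 10 mol %), CsF (3 equiv), anhydrous degassed 1,4-dioxane, 90 °C
Reagents that add atoms: none
Why: Suzuki–Miyaura coupling, in which the bulky electron-rich biarylphosphine is suited to biaryls with three ortho substituents and anhydrous fluoride activates the pinacol boronate without hydroxide or alkoxide, so both aryl esters and both ketones should come through unchanged.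

Step 7
Reactants: 10 2-acetyl-3,5-diisopropoxyphenyl 3-[3-acetyl-4,6-diisopropoxy-2-(4-isopropoxybenzoyloxy)phenyl]-4-methoxybenzoate
Product: 11 1-(2-hydroxy-4,6-diisopropoxyphenyl)-3-{3-[2-hydroxy-4,6-diisopropoxy-3-(3-(4-isopropoxyphenyl)-3-oxopropanoyl)phenyl]-4-methoxyphenyl}propane-1,3-dione
Conditions: KOtBu (6 equiv), THF (0.05 M), 0 °C to rt; then cold 1 M HCl
Reagents that add atoms: none
Why: tert-Butoxide deprotonates each acetyl methyl group, and each enolate carbon adds to the ester carbonyl held on the neighbouring ring oxygen through a six-membered cyclic transition state, after which the tetrahedral intermediate collapses with expulsion of the phenoxide, so that both aroyl groups pass from O to C and the C2–C3 bonds of both flavone units are formed. The closest known reaction type is the Baker–Venkataraman rearrangement of ortho-acyloxyacetophenones to ortho-hydroxydibenzoylmethanes, an intramolecular Claisen condensation, here expected to run twice and independently in one molecule. No ring is closed (the six-membered tetrahedral intermediates open again) and no stereocentre is created. The step needs each enolate to take the acyl group on its own ortho oxygen: the six-membered pathway is far easier than the medium-ring pathway to the remote ester, and dilution suppresses transfer between molecules. It also needs the aroyl group of unit 2 to leave from the oxygen beside the biaryl carbon, which is secured because that is the only acylated oxygen on that ring, the other ortho oxygen being an isopropyl ether, so that this oxygen becomes O1 and the aryl group ends at C8. Excess base drives the reaction by converting each product half into a diketonate–phenoxide dianion that is inert to further attack, and the bulk of tert-butoxide should keep it from attacking the shielded aryl esters directly.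

Step 8
Reactants: 11 1-(2-hydroxy-4,6-diisopropoxyphenyl)-3-{3-[2-hydroxy-4,6-diisopropoxy-3-(3-(4-isopropoxyphenyl)-3-oxopropanoyl)phenyl]-4-methoxyphenyl}propane-1,3-dione
Product: 12 8-[5-(5,7-diisopropoxy-4-oxo-4H-chromen-2-yl)-2-methoxyphenyl]-5,7-diisopropoxy-2-(4-isopropoxyphenyl)-4H-chromen-4-one
Conditions: p-toluenesulfonic acid monohydrate (0.3 equiv), toluene, 90 °C
Reagents that add atoms: none
Why: Acid-catalysed twofold cyclodehydration, in which the single free ortho phenol of each half adds to the distal carbonyl and the hemiketal loses water to give the pyranone, while a catalytic sulfonic acid should leave every isopropyl ether in place and so exclude ring opening and reclosure (Wessely–Moser rearrangement) that could move the aryl group from C8 to C6.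

Step 9
Reactants: 12 8-[5-(5,7-diisopropoxy-4-oxo-4H-chromen-2-yl)-2-methoxyphenyl]-5,7-diisopropoxy-2-(4-isopropoxyphenyl)-4H-chromen-4-one
Product: 13 bilobetin, 8-[5-(5,7-dihydroxy-4-oxo-4H-chromen-2-yl)-2-methoxyphenyl]-5,7-dihydroxy-2-(4-hydroxyphenyl)-4H-chromen-4-one
Conditions: BCl3 (15 equiv, 1 M in CH2Cl2), CH2Cl2, −78 to 0 °C; then H2O
Reagents that add atoms: none
Why: Lewis-acid ether cleavage, in which BCl3 coordinates each ether oxygen and chloride removes the secondary isopropyl group (fastest at the two 5-positions through chelation with the C4 carbonyls), whereas the lone methyl ether at C4' is primary, has no carbonyl neighbour to anchor boron, and should survive at or below 0 °C.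

Compound list
1 | 2,4,6-trihydroxyacetophenone | CC(=O)c1c(O)cc(O)cc1O | starting material
2 | 1-(2-hydroxy-4,6-diisopropoxyphenyl)ethanone | CC(=O)c1c(O)cc(OC(C)C)cc1OC(C)C | intermediate
3 | 1-(2-hydroxy-3-iodo-4,6-diisopropoxyphenyl)ethanone | CC(=O)c1c(O)c(I)c(OC(C)C)cc1OC(C)C | intermediate
4 | 4-isopropoxybenzoic acid | CC(C)Oc1ccc(cc1)C(O)=O | starting material
5 | 4-isopropoxybenzoyl chloride | CC(C)Oc1ccc(cc1)C(Cl)=O | intermediate
6 | 6-acetyl-2-iodo-3,5-diisopropoxyphenyl 4-isopropoxybenzoate | CC(=O)c1c(OC(=O)c2ccc(OC(C)C)cc2)c(I)c(OC(C)C)cc1OC(C)C | intermediate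
7 | 3-bromo-4-methoxybenzoic acid | COc1ccc(cc1Br)C(O)=O | starting material
8 | 2-acetyl-3,5-diisopropoxyphenyl 3-bromo-4-methoxybenzoate | COc1ccc(cc1Br)C(=O)Oc1cc(OC(C)C)cc(OC(C)C)c1C(C)=O | intermediate
9 | 2-acetyl-3,5-diisopropoxyphenyl 4-methoxy-3-(4,4,5,5-tetramethyl-1,3,2-dioxaborolan-2-yl)benzoate | COc1ccc(cc1B1OC(C)(C)C(C)(C)O1)C(=O)Oc1cc(OC(C)C)cc(OC(C)C)c1C(C)=O | intermediate
10 | 2-acetyl-3,5-diisopropoxyphenyl 3-[3-acetyl-4,6-diisopropoxy-2-(4-isopropoxybenzoyloxy)phenyl]-4-methoxybenzoate | COc1ccc(cc1-c1c(OC(C)C)cc(OC(C)C)c(C(C)=O)c1OC(=O)c1ccc(OC(C)C)cc1)C(=O)Oc1cc(OC(C)C)cc(OC(C)C)c1C(C)=O | intermediate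
11 | 1-(2-hydroxy-4,6-diisopropoxyphenyl)-3-{3-[2-hydroxy-4,6-diisopropoxy-3-(3-(4-isopropoxyphenyl)-3-oxopropanoyl)phenyl]-4-methoxyphenyl}propane-1,3-dione | COc1ccc(cc1-c1c(OC(C)C)cc(OC(C)C)c(C(=O)CC(=O)c2ccc(OC(C)C)cc2)c1O)C(=O)CC(=O)c1c(O)cc(OC(C)C)cc1OC(C)C | intermediate
12 | 8-[5-(5,7-diisopropoxy-4-oxo-4H-chromen-2-yl)-2-methoxyphenyl]-5,7-diisopropoxy-2-(4-isopropoxyphenyl)-4H-chromen-4-one | COc1ccc(cc1-c1c(OC(C)C)cc(OC(C)C)c2c(=O)cc(-c3ccc(OC(C)C)cc3)oc12)-c1cc(=O)c2c(OC(C)C)cc(OC(C)C)cc2o1 | intermediate
13 | bilobetin | COc1ccc(-c2cc(=O)c3c(O)cc(O)cc3o2)cc1-c1c(O)cc(O)c2c(=O)cc(-c3ccc(O)cc3)oc12 | target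

Total step count: 9. Longest linear sequence: 7 steps (steps 1, 2, 3, 6, 7, 8, 9 from compound 1; the branch through steps 1, 4, 5 is equally long).

Steps most likely to fail

Step 7. The second acyl transfer may lag behind the first, and tert-butoxide may attack an aryl ester from outside before its enolate forms, so that partly rearranged or deacylated material accumulates. The fallback runs the two transfers one after the other, with a ring closure in between. It sets out from 6. KOtBu in THF should give 1-(2-hydroxy-3-iodo-4,6-diisopropoxyphenyl)-3-(4-isopropoxyphenyl)propane-1,3-dione F1, and p-toluenesulfonic acid in toluene should close it to 8-iodo-5,7-diisopropoxy-2-(4-isopropoxyphenyl)-4H-chromen-4-one F2. Suzuki–Miyaura coupling of F2 with boronate 9 under the conditions of step 6 should give 2-acetyl-3,5-diisopropoxyphenyl 3-[5,7-diisopropoxy-2-(4-isopropoxyphenyl)-4-oxo-4H-chromen-8-yl]-4-methoxybenzoate F3. Its single ester should rearrange with LiN(SiMe3)2 in THF to 1-(2-hydroxy-4,6-diisopropoxyphenyl)-3-{3-[5,7-diisopropoxy-2-(4-isopropoxyphenyl)-4-oxo-4H-chromen-8-yl]-4-methoxyphenyl}propane-1,3-dione F4. Acid closure of F4 as in step 8 comes back to the route at 12.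

Step 6. Bond formation at an axis with three ortho substituents may be slow enough that protodeiodination and protodeboronation take over, and long heating with fluoride may begin to cleave or shift the aryl esters. Acyl migration at this stage would only anticipate step 7, but ester cleavage would not be recoverable. The fallback makes the biaryl bond before any aryl ester exists. It sets out from 3, which is coupled with purchased 3-borono-4-methoxybenzoic acid F5 (Pd(OAc)2, SPhos, K3PO4, dioxane–water, 80 °C) to give 3-(3-acetyl-2-hydroxy-4,6-diisopropoxyphenyl)-4-methoxybenzoic acid F6. Steglich esterification of F6 with excess phenol 2 (N,N'-dicyclohexylcarbodiimide, 4-(dimethylamino)pyridine) should give 2-acetyl-3,5-diisopropoxyphenyl 3-(3-acetyl-2-hydroxy-4,6-diisopropoxyphenyl)-4-methoxybenzoate F7. This relies on the phenol of F6, wedged between the acetyl group and the aryl ring, not competing with phenol 2. Aroylation of F7 with acid chloride 5 (Et3N, 4-(dimethylamino)pyridine, CH2Cl2) comes back to the route at 10.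

Step 1. Partial alkylation with a sluggish secondary halide may stop at the mono-ether or run on to the tri-ether, and loss of the bromide by elimination may starve the reaction. The fallback separates exhaustive alkylation from selective unmasking. It sets out from 1, which with excess 2-iodopropane and Cs2CO3 in N,N-dimethylformamide at 80 °C should give 1-(2,4,6-triisopropoxyphenyl)ethanone F8. BCl3 (1 equiv, CH2Cl2, −78 °C) should then remove one of the two equivalent ortho isopropyl groups through chelation to the acetyl carbonyl. This comes back to the route at 2.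

Further compounds
F1 | step 7 | 1-(2-hydroxy-3-iodo-4,6-diisopropoxyphenyl)-3-(4-isopropoxyphenyl)propane-1,3-dione | O=C(CC(=O)c1ccc(OC(C)C)cc1)c1c(O)c(I)c(OC(C)C)cc1OC(C)C
F2 | step 7 | 8-iodo-5,7-diisopropoxy-2-(4-isopropoxyphenyl)-4H-chromen-4-one | CC(C)Oc1ccc(cc1)-c1cc(=O)c2c(OC(C)C)cc(OC(C)C)c(I)c2o1
F3 | step 7 | 2-acetyl-3,5-diisopropoxyphenyl 3-[5,7-diisopropoxy-2-(4-isopropoxyphenyl)-4-oxo-4H-chromen-8-yl]-4-methoxybenzoate | COc1ccc(cc1-c1c(OC(C)C)cc(OC(C)C)c2c(=O)cc(-c3ccc(OC(C)C)cc3)oc12)C(=O)Oc1cc(OC(C)C)cc(OC(C)C)c1C(C)=O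
F4 | step 7 | 1-(2-hydroxy-4,6-diisopropoxyphenyl)-3-{3-[5,7-diisopropoxy-2-(4-isopropoxyphenyl)-4-oxo-4H-chromen-8-yl]-4-methoxyphenyl}propane-1,3-dione | COc1ccc(cc1-c1c(OC(C)C)cc(OC(C)C)c2c(=O)cc(-c3ccc(OC(C)C)cc3)oc12)C(=O)CC(=O)c1c(O)cc(OC(C)C)cc1OC(C)C
F5 | step 6 | 3-borono-4-methoxybenzoic acid (purchased) | COc1ccc(cc1B(O)O)C(O)=O
F6 | step 6 | 3-(3-acetyl-2-hydroxy-4,6-diisopropoxyphenyl)-4-methoxybenzoic acid | COc1ccc(cc1-c1c(O)c(C(C)=O)c(OC(C)C)cc1OC(C)C)C(O)=O
F7 | step 6 | 2-acetyl-3,5-diisopropoxyphenyl 3-(3-acetyl-2-hydroxy-4,6-diisopropoxyphenyl)-4-methoxybenzoate | COc1ccc(cc1-c1c(O)c(C(C)=O)c(OC(C)C)cc1OC(C)C)C(=O)Oc1cc(OC(C)C)cc(OC(C)C)c1C(C)=O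
F8 | step 1 | 1-(2,4,6-triisopropoxyphenyl)ethanone | CC(=O)c1c(OC(C)C)cc(OC(C)C)cc1OC(C)C
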